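The flavone is disconnected across the pyranone so that O1–C8a, C4–C4a and O1–C2 are all made in one flask. Ring A carries the C4 acyl group on C4a and O1 on the neighbouring C8a, with the 5-oxygen next to C4a: exactly what a 3-alkoxybenzyne leaves behind when it inserts into a carboxylate C–O bond. A 2-silylaryl triflate holding the 5-, 6- and 7-oxygens (C8 still H) therefore meets a β-chloro-α-methoxycinnamic acid that brings ring B, C2, C3 with its methoxy group, and C4. Insertion gives an o-acylphenoxide that displaces chloride to close the pyranone; C8 methoxylation and debenzylation finish the synthesis.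

Key step: step 13

Assumption: the β-chloro acrylate made in step 11 and the compounds derived from it are drawn as E isomers; an E/Z mixture would serve equally, because the ring closure in step 13 passes through a freely rotating enolate.

Step 1
Reactants: 1 methyl 3,5-dihydroxy-4-methoxybenzoate
Product: 2 methyl 3,5-bis(benzyloxy)-4-methoxybenzoate
Conditions: BnBr, K2CO3, DMF, 60 °C
Reagents that add atoms: benzyl bromide, BrCc1ccccc1
Why: Williamson ether synthesis on two equivalent, unhindered phenols with a reactive benzylic halide should proceed cleanly, the methyl ester being inert to carbonate.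

Step 2
Reactants: 2 methyl 3,5-bis(benzyloxy)-4-methoxybenzoate
Product: 3 [3,5-bis(benzyloxy)-4-methoxyphenyl]methanol
Conditions: LiAlH4, THF, 0 °C; aqueous work-up
Reagents that add atoms: none
Why: Hydride reduction of an aryl ester to the benzylic alcohol with LiAlH4 is routine and should leave the aryl benzyl and methyl ethers untouched.

Step 3
Reactants: 3 [3,5-bis(benzyloxy)-4-methoxyphenyl]methanol
Product: 4 3,5-bis(benzyloxy)-4-methoxybenzaldehyde
Conditions: MnO2, CH2Cl2, rt
Reagents that add atoms: none
Why: Activated MnO2 oxidises benzylic alcohols selectively to the aldehyde stage (benzylic alcohol oxidation) without touching the ethers.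

Step 4
Reactants: 4 3,5-bis(benzyloxy)-4-methoxybenzaldehyde
Product: 6 3,5-bis(benzyloxy)-4-methoxyphenol, via aryl formate 5 (not isolated)
Conditions: mCPBA, CH2Cl2, 0 °C → rt; then K2CO3 (cat.), MeOH, rt
Reagents that add atoms: meta-chloroperbenzoic acid, O=C(OO)c1cccc(Cl)c1
Why: In this Dakin-type Baeyer–Villiger oxidation the para-methoxy-substituted aryl group should migrate in preference to hydride, giving formate 5, which methanolysis converts into the phenol.

Step 5
Reactants: 6 3,5-bis(benzyloxy)-4-methoxyphenol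
Product: 7 3,5-bis(benzyloxy)-2-bromo-4-methoxyphenol
Conditions: NBS (1.0 equiv), CH2Cl2, −78 → 0 °C
Reagents that add atoms: N-bromosuccinimide, O=C1CCC(=O)N1Br
Why: Electrophilic aromatic bromination ortho to the free hydroxyl can give only one monobromide because the two open positions of the symmetric phenol are equivalent, and slow addition at low temperature should limit dibromination.

Step 6
Reactants: 7 3,5-bis(benzyloxy)-2-bromo-4-methoxyphenol
Product: 10 3,5-bis(benzyloxy)-4-methoxy-2-(trimethylsilyl)phenyl trifluoromethanesulfonate, via aryl trimethylsilyl ether 8 (not isolated), via lithium 2-silylphenoxide 9 (not isolated)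
Conditions: HMDS, THF, 70 °C, then evaporate; n-BuLi, THF, −100 → −78 °C; Tf2O, −100 → −78 °C
Reagents that add atoms: hexamethyldisilazane, C[Si](C)(C)N[Si](C)(C)C; trifluoromethanesulfonic anhydride, O=S(=O)(OS(=O)(=O)C(F)(F)F)C(F)(F)F
Why: O-silylation, bromine–lithium exchange and retro-Brook migration of silicon from oxygen to carbon should deliver phenoxide 9, which Tf2O traps, the standard one-flask entry to 2-silylaryl triflates in which halogen–metal exchange at −100 °C outruns benzylic deprotonation.

Step 7
Reactants: 11 2-methoxyhydroquinone (2-methoxybenzene-1,4-diol)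
Product: 12 1,4-bis(benzyloxy)-2-methoxybenzene
Conditions: BnBr, K2CO3, DMF, 60 °C, under N2
Reagents that add atoms: benzyl bromide, BrCc1ccccc1
Why: Williamson ether synthesis on both phenols should be clean if air is excluded, since the hydroquinone is oxidised easily under base.

Step 8
Reactants: 12 1,4-bis(benzyloxy)-2-methoxybenzene
Product: 13 2,5-bis(benzyloxy)-4-methoxybenzaldehyde
Conditions: POCl3, DMF, 0 → 70 °C; then H2O
Reagents that add atoms: N,N-dimethylformamide, CN(C)C=O; water, O
Why: Vilsmeier–Haack formylation of the 1,2,4-trialkoxybenzene should occur at the one carbon that is para to the methoxy group, ortho to a benzyloxy group and not flanked by two substituents.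

Step 9
Reactants: 13 2,5-bis(benzyloxy)-4-methoxybenzaldehyde; 14 methyl methoxyacetate
Product: 16 methyl 3-[2,5-bis(benzyloxy)-4-methoxyphenyl]-3-hydroxy-2-methoxypropanoate (racemic syn/anti mixture), via lithium ester enolate 15 (not isolated)
Conditions: LiN(iPr)2, THF, −78 °C; then 13; AcOH quench
Reagents that add atoms: none
Why: Aldol addition of the preformed lithium enolate of an α-alkoxy ester to a non-enolisable aldehyde is reliable; the two new stereocentres are formed without control because both are erased in steps 10 and 11.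

Step 10
Reactants: 16 methyl 3-[2,5-bis(benzyloxy)-4-methoxyphenyl]-3-hydroxy-2-methoxypropanoate
Product: 17 methyl 3-[2,5-bis(benzyloxy)-4-methoxyphenyl]-2-methoxy-3-oxopropanoate (racemic)
Conditions: Dess–Martin periodinane, CH2Cl2, rt
Reagents that add atoms: none
Why: Dess–Martin oxidation should convert the benzylic secondary alcohol into the aryl ketone under near-neutral conditions that avoid retro-aldol cleavage; the remaining enolisable stereocentre is racemic and disappears in step 11.

Step 11
Reactants: 17 methyl 3-[2,5-bis(benzyloxy)-4-methoxyphenyl]-2-methoxy-3-oxopropanoate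
Product: 18 methyl (E)-3-[2,5-bis(benzyloxy)-4-methoxyphenyl]-3-chloro-2-methoxyprop-2-enoate
Conditions: (COCl)2, DMF, CH2Cl2, 0 → 40 °C
Reagents that add atoms: oxalyl chloride, O=C(Cl)C(=O)Cl
Why: Vilsmeier-type deoxychlorination of a β-keto ester: the enol oxygen is activated as an iminium ether and chloride substitutes at the β-carbon by addition–elimination, while the fully substituted α-carbon rules out C-formylation.

Step 12
Reactants: 18 methyl (E)-3-[2,5-bis(benzyloxy)-4-methoxyphenyl]-3-chloro-2-methoxyprop-2-enoate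
Product: 19 (E)-3-[2,5-bis(benzyloxy)-4-methoxyphenyl]-3-chloro-2-methoxyprop-2-enoic acid
Conditions: LiOH, THF–MeOH–H2O, 0 °C → rt; then 1 M HCl
Reagents that add atoms: lithium hydroxide, [Li+].[OH-]
Why: Saponification should occur at the ester carbonyl because the chlorine-bearing carbon is tetrasubstituted, shielded by the ortho-benzyloxy aryl group and deactivated by that donor ring, and there is no α-hydrogen for dehydrochlorination.

Step 13
Reactants: 10 3,5-bis(benzyloxy)-4-methoxy-2-(trimethylsilyl)phenyl trifluoromethanesulfonate; 19 (E)-3-[2,5-bis(benzyloxy)-4-methoxyphenyl]-3-chloro-2-methoxyprop-2-enoic acid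
Product: 23 5,7-bis(benzyloxy)-2-[2,5-bis(benzyloxy)-4-methoxyphenyl]-3,6-dimethoxy-4H-chromen-4-one, via caesium carboxylate 20 (not isolated), via alkoxybenzyne 21 (not isolated), via o-acylphenoxide 22 (not isolated)
Conditions: 19 pre-stirred with CsF (4 equiv), then 10 (1.5 equiv), THF, 125 °C, sealed tube
Reagents that add atoms: none
Why: Fluoride removes the silyl group of 10 with loss of triflate to release aryne 21, the carboxylate oxygen of 20 adds to the aryne carbon remote from the flanking benzyloxy group (future C8a), and the aryl anion thus placed on the future C4a attacks the adjacent ester carbonyl so that the acyl group moves from oxygen to carbon and phenoxide 22 results, a net insertion of the aryne into the carboxyl C–O bond. The closest known reaction type is the fluoride-induced insertion of arynes into the C–O bond of carboxylic acids to give o-hydroxyaryl ketones, which is known to run on in the same flask to chromanones and flavones when the acid is α,β-unsaturated. The pyranone then closes by 6-endo-trig oxa-Michael addition of the phenoxide to the chlorine-bearing β-carbon and loss of chloride from the resulting enolate (addition–elimination), which forms O1–C2 with the 3-methoxy group already in place and makes both alkene geometries converge. No stereocentre is created. The selectivity required is regiochemical (carboxylate at C8a, acyl at C4a) and is secured by the benzyloxy group beside the triple bond, which stabilises the developing negative charge on the neighbouring carbon inductively, while C8 carries only hydrogen and offers no competing bias; hot aprotic THF, slow aryne release and carboxylate 20 preformed with excess CsF should favour the acyl shift over protonation of the aryl anion.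

Step 14
Reactants: 23 5,7-bis(benzyloxy)-2-[2,5-bis(benzyloxy)-4-methoxyphenyl]-3,6-dimethoxy-4H-chromen-4-one
Product: 24 7-(benzyloxy)-2-[2,5-bis(benzyloxy)-4-methoxyphenyl]-5-hydroxy-3,6-dimethoxy-4H-chromen-4-one
Conditions: MgBr2·OEt2, toluene–Et2O, 60 °C; then 1 M HCl
Reagents that add atoms: none
Why: Chelation-assisted ether cleavage: magnesium held between the C4 carbonyl and the peri 5-oxygen activates only that benzyl ether towards bromide, so the other three benzyl ethers and the less easily displaced methyl ethers should remain.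

Step 15
Reactants: 24 7-(benzyloxy)-2-[2,5-bis(benzyloxy)-4-methoxyphenyl]-5-hydroxy-3,6-dimethoxy-4H-chromen-4-one
Product: 25 7-(benzyloxy)-2-[2,5-bis(benzyloxy)-4-methoxyphenyl]-8-bromo-5-hydroxy-3,6-dimethoxy-4H-chromen-4-one
Conditions: NBS (1.05 equiv), CH2Cl2, 0 °C
Reagents that add atoms: N-bromosuccinimide, O=C1CCC(=O)N1Br
Why: Electrophilic aromatic bromination should go to C8, the only open carbon of ring A, which is para to the free 5-hydroxyl and ortho to the 7-benzyloxy group and hence far more nucleophilic than the open carbons of ring B on the electron-poor chromone.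

Step 16
Reactants: 25 7-(benzyloxy)-2-[2,5-bis(benzyloxy)-4-methoxyphenyl]-8-bromo-5-hydroxy-3,6-dimethoxy-4H-chromen-4-one
Product: 26 7-(benzyloxy)-2-[2,5-bis(benzyloxy)-4-methoxyphenyl]-5-hydroxy-3,6,8-trimethoxy-4H-chromen-4-one
Conditions: NaOMe, CuBr, MeOH–DMF, 110 °C; then dilute HCl
Reagents that add atoms: sodium methoxide, [Na+].[O-]C
Why: Copper-mediated Ullmann-type methoxylation of an aryl bromide is established for 8-bromo-5-hydroxyflavones, the 5-hydroxyl simply being carried as its phenoxide.

Step 17
Reactants: 26 7-(benzyloxy)-2-[2,5-bis(benzyloxy)-4-methoxyphenyl]-5-hydroxy-3,6,8-trimethoxy-4H-chromen-4-one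
Product: 27 5,7,2',5'-tetrahydroxy-3,6,8,4'-tetramethoxyflavone (5,7-dihydroxy-2-(2,5-dihydroxy-4-methoxyphenyl)-3,6,8-trimethoxy-4H-chromen-4-one)
Conditions: H2 (1 atm), 10% Pd/C, EtOAc–MeOH, rt; work-up under argon
Reagents that add atoms: none
Why: Catalytic hydrogenolysis should cleave the three remaining benzyl ethers while the fully substituted C2–C3 double bond and the methyl ethers survive these mild conditions.

Compound list
1 | methyl 3,5-dihydroxy-4-methoxybenzoate | COC(=O)c1cc(O)c(OC)c(O)c1 | starting material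
2 | methyl 3,5-bis(benzyloxy)-4-methoxybenzoate | COC(=O)c1cc(OCc2ccccc2)c(OC)c(OCc2ccccc2)c1 | intermediate
3 | [3,5-bis(benzyloxy)-4-methoxyphenyl]methanol | OCc1cc(OCc2ccccc2)c(OC)c(OCc2ccccc2)c1 | intermediate
4 | 3,5-bis(benzyloxy)-4-methoxybenzaldehyde | O=Cc1cc(OCc2ccccc2)c(OC)c(OCc2ccccc2)c1 | intermediate
5 | 3,5-bis(benzyloxy)-4-methoxyphenyl formate | O=COc1cc(OCc2ccccc2)c(OC)c(OCc2ccccc2)c1 | intermediate (not isolated)
6 | 3,5-bis(benzyloxy)-4-methoxyphenol | Oc1cc(OCc2ccccc2)c(OC)c(OCc2ccccc2)c1 | intermediate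
7 | 3,5-bis(benzyloxy)-2-bromo-4-methoxyphenol | Oc1cc(OCc2ccccc2)c(OC)c(OCc2ccccc2)c1Br | intermediate
8 | [3,5-bis(benzyloxy)-2-bromo-4-methoxyphenoxy]trimethylsilane | C[Si](C)(C)Oc1cc(OCc2ccccc2)c(OC)c(OCc2ccccc2)c1Br | intermediate (not isolated)
9 | lithium 3,5-bis(benzyloxy)-4-methoxy-2-(trimethylsilyl)phenolate | [Li+].[O-]c1cc(OCc2ccccc2)c(OC)c(OCc2ccccc2)c1[Si](C)(C)C | intermediate (not isolated)
10 | 3,5-bis(benzyloxy)-4-methoxy-2-(trimethylsilyl)phenyl trifluoromethanesulfonate | COc1c(OCc2ccccc2)cc(OS(=O)(=O)C(F)(F)F)c([Si](C)(C)C)c1OCc1ccccc1 | intermediate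
11 | 2-methoxyhydroquinone (2-methoxybenzene-1,4-diol) | COc1cc(O)ccc1O | starting material
12 | 1,4-bis(benzyloxy)-2-methoxybenzene | COc1cc(OCc2ccccc2)ccc1OCc1ccccc1 | intermediate
13 | 2,5-bis(benzyloxy)-4-methoxybenzaldehyde | COc1cc(OCc2ccccc2)c(C=O)cc1OCc1ccccc1 | intermediate
14 | methyl methoxyacetate | COCC(=O)OC | starting material
15 | lithium 1,2-dimethoxyethen-1-olate (lithium enolate of 14) | [Li+].[O-]C(OC)=COC | intermediate (not isolated)
16 | methyl 3-[2,5-bis(benzyloxy)-4-methoxyphenyl]-3-hydroxy-2-methoxypropanoate (racemic, syn/anti mixture) | COC(C(=O)OC)C(O)c1cc(OCc2ccccc2)c(OC)cc1OCc1ccccc1 | intermediate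
17 | methyl 3-[2,5-bis(benzyloxy)-4-methoxyphenyl]-2-methoxy-3-oxopropanoate (racemic) | COC(C(=O)OC)C(=O)c1cc(OCc2ccccc2)c(OC)cc1OCc1ccccc1 | intermediate
18 | methyl (E)-3-[2,5-bis(benzyloxy)-4-methoxyphenyl]-3-chloro-2-methoxyprop-2-enoate | CO/C(C(=O)OC)=C(/Cl)c1cc(OCc2ccccc2)c(OC)cc1OCc1ccccc1 | intermediate
19 | (E)-3-[2,5-bis(benzyloxy)-4-methoxyphenyl]-3-chloro-2-methoxyprop-2-enoic acid | CO/C(C(=O)O)=C(/Cl)c1cc(OCc2ccccc2)c(OC)cc1OCc1ccccc1 | intermediate
20 | caesium (E)-3-[2,5-bis(benzyloxy)-4-methoxyphenyl]-3-chloro-2-methoxyprop-2-enoate | [Cs+].CO/C(C(=O)[O-])=C(/Cl)c1cc(OCc2ccccc2)c(OC)cc1OCc1ccccc1 | intermediate (not isolated)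
21 | 3,5-bis(benzyloxy)-4-methoxybenzyne (3,5-bis(benzyloxy)-4-methoxy-1,2-didehydrobenzene) | COC1=C(OCc2ccccc2)C#CC=C1OCc1ccccc1 | intermediate (not isolated)
22 | caesium 3,5-bis(benzyloxy)-2-{(E)-3-[2,5-bis(benzyloxy)-4-methoxyphenyl]-3-chloro-2-methoxyprop-2-enoyl}-4-methoxyphenolate | [Cs+].CO/C(C(=O)c1c([O-])cc(OCc2ccccc2)c(OC)c1OCc1ccccc1)=C(/Cl)c1cc(OCc2ccccc2)c(OC)cc1OCc1ccccc1 | intermediate (not isolated)
23 | 5,7-bis(benzyloxy)-2-[2,5-bis(benzyloxy)-4-methoxyphenyl]-3,6-dimethoxy-4H-chromen-4-one | COc1cc(OCc2ccccc2)c(-c2oc3cc(OCc4ccccc4)c(OC)c(OCc4ccccc4)c3c(=O)c2OC)cc1OCc1ccccc1 | intermediate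
24 | 7-(benzyloxy)-2-[2,5-bis(benzyloxy)-4-methoxyphenyl]-5-hydroxy-3,6-dimethoxy-4H-chromen-4-one | COc1cc(OCc2ccccc2)c(-c2oc3cc(OCc4ccccc4)c(OC)c(O)c3c(=O)c2OC)cc1OCc1ccccc1 | intermediate
25 | 7-(benzyloxy)-2-[2,5-bis(benzyloxy)-4-methoxyphenyl]-8-bromo-5-hydroxy-3,6-dimethoxy-4H-chromen-4-one | COc1cc(OCc2ccccc2)c(-c2oc3c(Br)c(OCc4ccccc4)c(OC)c(O)c3c(=O)c2OC)cc1OCc1ccccc1 | intermediate
26 | 7-(benzyloxy)-2-[2,5-bis(benzyloxy)-4-methoxyphenyl]-5-hydroxy-3,6,8-trimethoxy-4H-chromen-4-one | COc1cc(OCc2ccccc2)c(-c2oc3c(OC)c(OCc4ccccc4)c(OC)c(O)c3c(=O)c2OC)cc1OCc1ccccc1 | intermediate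
27 | 5,7,2',5'-tetrahydroxy-3,6,8,4'-tetramethoxyflavone | COc1cc(O)c(-c2oc3c(OC)c(O)c(OC)c(O)c3c(=O)c2OC)cc1O | target

Total step count: 17. Longest linear sequence: 11 steps (steps 1–6, then 13–17; the ring B branch, steps 7–12 followed by 13–17, is equally long).

Steps most likely to fail

1. Step 13. The aryl anion formed after carboxylate addition may be protonated before the acyl group shifts, which leaves plain O-arylation. The carboxylate may also add at the wrong aryne carbon, or the chloride displacement may stall at the open-chain stage. The fallback makes the same aryl anion stepwise, with its position fixed by a bromine atom. It sets out from bromophenol 7 and acid 19: Steglich esterification (DCC, DMAP, CH2Cl2, rt) should give the aryl ester 3,5-bis(benzyloxy)-2-bromo-4-methoxyphenyl (E)-3-[2,5-bis(benzyloxy)-4-methoxyphenyl]-3-chloro-2-methoxyprop-2-enoate F1. Bromine–lithium exchange (n-BuLi, THF, −100 °C) then places the carbanion beside the ester and triggers an anionic Fries-type shift of the acyl group from oxygen to carbon. After an AcOH quench this should give the o-hydroxyaryl ketone (E)-1-[2,4-bis(benzyloxy)-6-hydroxy-3-methoxyphenyl]-3-[2,5-bis(benzyloxy)-4-methoxyphenyl]-3-chloro-2-methoxyprop-2-en-1-one F2. Cs2CO3 in DMF at 60 °C would close the pyranone by addition–elimination, and the route is rejoined at 23.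

2. Step 16. The bromine may be lost reductively under the copper conditions, or methoxide may open the pyranone at the temperature the substitution needs. The fallback introduces the 8-oxygen as a phenol and sets out from 24, so that step 15 is bypassed as well. Elbs persulfate oxidation (K2S2O8, aqueous KOH–pyridine, rt) para to the 5-hydroxyl should give the sulfate ester potassium 7-(benzyloxy)-2-[2,5-bis(benzyloxy)-4-methoxyphenyl]-5-hydroxy-3,6-dimethoxy-4-oxo-4H-chromen-8-yl sulfate F3. Brief hydrolysis (dilute HCl, Na2SO3, 80 °C) should release the quinol 7-(benzyloxy)-2-[2,5-bis(benzyloxy)-4-methoxyphenyl]-5,8-dihydroxy-3,6-dimethoxy-4H-chromen-4-one F4, which is to be handled under argon. Methylation with MeI (1.0 equiv) and K2CO3 in acetone at rt should take place only at the 8-hydroxyl, because the 5-hydroxyl is tied up in a hydrogen bond to the C4 carbonyl, and the route is rejoined at 26.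

3. Step 12. Hydroxide may attack the chlorine-bearing alkene carbon instead of the ester, returning a β-keto acid that decarboxylates. The fallback reaches the acid at the aldehyde oxidation level, so that no ester is cleaved next to the vinyl chloride; it sets out from 17 and bypasses step 11 as well. Krapcho dealkoxycarbonylation (LiCl, wet DMSO, 150 °C) should give the ketone 1-[2,5-bis(benzyloxy)-4-methoxyphenyl]-2-methoxyethan-1-one F5. Vilsmeier–Haack–Arnold chloroformylation (POCl3, DMF, 60 °C; then H2O) should convert it into the β-chloro enal (E)-3-[2,5-bis(benzyloxy)-4-methoxyphenyl]-3-chloro-2-methoxyprop-2-enal F6 (either geometry serves). Pinnick oxidation (NaClO2, NaH2PO4, 2-methyl-2-butene, t-BuOH–H2O, rt) then delivers the acid, and the route is rejoined at 19.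

Further compounds
F1 | step 13 | 3,5-bis(benzyloxy)-2-bromo-4-methoxyphenyl (E)-3-[2,5-bis(benzyloxy)-4-methoxyphenyl]-3-chloro-2-methoxyprop-2-enoate | CO/C(C(=O)Oc1cc(OCc2ccccc2)c(OC)c(OCc2ccccc2)c1Br)=C(/Cl)c1cc(OCc2ccccc2)c(OC)cc1OCc1ccccc1
F2 | step 13 | (E)-1-[2,4-bis(benzyloxy)-6-hydroxy-3-methoxyphenyl]-3-[2,5-bis(benzyloxy)-4-methoxyphenyl]-3-chloro-2-methoxyprop-2-en-1-one | CO/C(C(=O)c1c(O)cc(OCc2ccccc2)c(OC)c1OCc1ccccc1)=C(/Cl)c1cc(OCc2ccccc2)c(OC)cc1OCc1ccccc1
F3 | step 16 | potassium 7-(benzyloxy)-2-[2,5-bis(benzyloxy)-4-methoxyphenyl]-5-hydroxy-3,6-dimethoxy-4-oxo-4H-chromen-8-yl sulfate | [K+].COc1cc(OCc2ccccc2)c(-c2oc3c(OS(=O)(=O)[O-])c(OCc4ccccc4)c(OC)c(O)c3c(=O)c2OC)cc1OCc1ccccc1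
F4 | step 16 | 7-(benzyloxy)-2-[2,5-bis(benzyloxy)-4-methoxyphenyl]-5,8-dihydroxy-3,6-dimethoxy-4H-chromen-4-one | COc1cc(OCc2ccccc2)c(-c2oc3c(O)c(OCc4ccccc4)c(OC)c(O)c3c(=O)c2OC)cc1OCc1ccccc1
F5 | step 12 | 1-[2,5-bis(benzyloxy)-4-methoxyphenyl]-2-methoxyethan-1-one | COCC(=O)c1cc(OCc2ccccc2)c(OC)cc1OCc1ccccc1
F6 | step 12 | (E)-3-[2,5-bis(benzyloxy)-4-methoxyphenyl]-3-chloro-2-methoxyprop-2-enal | CO/C(C=O)=C(/Cl)c1cc(OCc2ccccc2)c(OC)cc1OCc1ccccc1
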